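The flavan is cut at C4–C4a. The pyran ring is closed by a gold(I)-catalysed 6-endo-dig hydroarylation of an aryl propargyl ether in which the O1–C2 bond and the S centre at C2 already exist. The step exploits the substitution of ring A: C4a is the only unsubstituted carbon ortho to O1, because C8 carries the prenyl group, so the alkyne tethered to O1 can only join its terminal carbon to C4a. One operation therefore forms C4–C4a and the heterocycle and leaves C2 untouched. The precursor is the (S)-1-arylprop-2-ynyl ether of 3-methoxy-2-prenyl-5-(triisopropylsilyloxy)phenol; its ring B carries two mesylates, which hold back ionisation of the C2–O1 bond.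

Key step: step 7

Assumption: which enantiomer of the pybox ligand gives the (S)-ether in step 5 is settled by a trial run; the antipodal ligand gives the antipode, so the (S) series is reachable either way.

Remark on protecting groups: ring B is carried as its bis(methanesulfonate), because a carboxylic ester ortho to the carbinol could migrate onto the magnesium alkoxide of step 4 and open a path to an ortho-quinone methide, whereas a sulfonyl group cannot migrate in this way and comes off at −78 °C in step 9; TIPS is used on ring A for selectivity in step 2 and stability in step 6.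

Step 1
Reactants: 1 phloroglucinol; 2 prenyl bromide
Product: 3 2-(3-methylbut-2-en-1-yl)benzene-1,3,5-triol (2-prenylphloroglucinol)
Conditions: 1 (3 equiv), DBU (1 equiv), THF, 0 °C → rt
Reagents that add atoms: none
Why: Friedel–Crafts-type C-alkylation of the ambident phloroglucinol anion, a known C-prenylation; the three ring carbons are equivalent, so only the degree of alkylation has to be held, which the excess of cheap 1 should do.

Step 2
Reactants: 3 2-prenylphloroglucinol
Product: 4 2-(3-methylbut-2-en-1-yl)-5-(triisopropylsilyloxy)benzene-1,3-diol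
Conditions: TIPSCl (1.0 equiv), imidazole, DMF, −20 → 0 °C
Reagents that add atoms: triisopropylsilyl chloride, CC(C)[Si](Cl)(C(C)C)C(C)C
Why: Imidazole-mediated O-silylation under steric control; the hydroxyl para to the prenyl group has two ring hydrogens as neighbours, whereas each of the other two sits next to the prenyl chain, so the bulky silyl chloride should take the para oxygen first.

Step 3
Reactants: 5 2,4-dihydroxybenzaldehyde
Product: 6 4-formyl-1,3-phenylene dimethanesulfonate
Conditions: MsCl (2.3 equiv), Et3N, CH2Cl2, 0 °C
Reagents that add atoms: methanesulfonyl chloride, CS(=O)(=O)Cl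
Why: Standard O-sulfonylation of both phenols; the mesylates make ring B electron-poor and carry no group that can be transferred to a neighbouring alkoxide.

Step 4
Reactants: 6 4-formyl-1,3-phenylene dimethanesulfonate; 7 ethynylmagnesium bromide
Product: 9 rac-1-[2,4-bis(methanesulfonyloxy)phenyl]prop-2-yn-1-yl acetate, via magnesium alkoxide 8 (not isolated)
Conditions: THF, −40 → 0 °C; then Ac2O, 0 °C → rt
Reagents that add atoms: acetic anhydride, CC(=O)OC(C)=O
Why: Grignard 1,2-addition to the aldehyde followed by O-acetylation of the magnesium alkoxide in the same flask; substitution at sulfur needs a near-linear arrangement that a six-membered cyclic transition state cannot provide, so the ortho mesylate should stay in place, and the racemate is wanted because step 5 is stereoconvergent.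

Step 5
Reactants: 9 rac-1-[2,4-bis(methanesulfonyloxy)phenyl]prop-2-yn-1-yl acetate; 4 2-(3-methylbut-2-en-1-yl)-5-(triisopropylsilyloxy)benzene-1,3-diol
Product: 10 3-{[(1S)-1-[2,4-bis(methanesulfonyloxy)phenyl]prop-2-yn-1-yl]oxy}-2-(3-methylbut-2-en-1-yl)-5-(triisopropylsilyloxy)phenol
Conditions: Cu(OTf)·½C6H6 (5 mol%), Ph-pybox (10 mol%, enantiomer giving the S ether), iPr2NEt (1.2 equiv), 4 (2.5 equiv), THF, −20 → 0 °C
Reagents that add atoms: none
Why: Copper-catalysed asymmetric propargylic etherification, in which both enantiomers of 9 converge on one copper allenylidene and the phenol adds to its γ-carbon on the face left open by the pybox ligand, which sets C2 as S; the two hydroxyls of 4 are equivalent, the excess diol should hold the reaction at the mono-ether, and the TIPS group shields the two free ring carbons against C-propargylation.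

Step 6
Reactants: 10 the (S)-propargyl ether phenol
Product: 11 4-{(1S)-1-[3-methoxy-2-(3-methylbut-2-en-1-yl)-5-(triisopropylsilyloxy)phenoxy]prop-2-yn-1-yl}-1,3-phenylene dimethanesulfonate
Conditions: MeI, K2CO3, acetone, rt
Reagents that add atoms: iodomethane, CI
Why: Williamson O-methylation of the one remaining phenol; carbonate is too weak a base to touch the propargylic C–H at C2, the alkyne C–H, the aryl mesylates or the TIPS ether.

Step 7
Reactants: 11 the (S)-aryl propargyl ether
Product: 12 4-[(2S)-7-methoxy-8-(3-methylbut-2-en-1-yl)-5-(triisopropylsilyloxy)-2H-chromen-2-yl]-1,3-phenylene dimethanesulfonate (the (2S)-flav-3-ene)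
Conditions: [(JohnPhos)Au(MeCN)]SbF6 (3 mol%), CH2Cl2, 0 °C → rt, dark
Reagents that add atoms: none
Why: Cationic gold(I) binds the terminal alkyne, C4a attacks the terminal alkyne carbon in a Friedel–Crafts manner, and rearomatisation followed by protodeauration should release the 2H-chromene. The closest known reaction type is the gold(I)- or platinum-catalysed intramolecular hydroarylation of aryl propargyl ethers to 2H-chromenes. The pyran ring closes in the 6-endo-dig mode through the new C4–C4a bond. No stereocentre is formed, and C2 keeps its S configuration because the C2–O1 bond is not broken at any stage. The step needs attack by C4a alone, no ionisation of the propargylic and benzylic C2–O1 bond and no enyne reaction with the prenyl alkene; these are secured by C8 being blocked while C4a is activated by O1 and O5 (ortho) and the 7-methoxy group (para), by the two mesylates that make ring B a poor cation-stabilising group, and by the prenyl alkene being too remote to reach the alkyne without a medium ring. Working at or below room temperature keeps the thermal Claisen pathway, which would scramble C2, closed.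

Step 8
Reactants: 12 the (2S)-flav-3-ene
Product: 13 4-[(2S)-7-methoxy-8-(3-methylbut-2-en-1-yl)-5-(triisopropylsilyloxy)-3,4-dihydro-2H-chromen-2-yl]-1,3-phenylene dimethanesulfonate
Conditions: 2-nitrobenzenesulfonylhydrazide, Et3N, CH2Cl2, rt
Reagents that add atoms: none
Why: Diimide reduction, a concerted syn transfer of two hydrogens from HN=NH made in the flask, should reduce the cis-disubstituted C3=C4 alkene well before the trisubstituted prenyl alkene and cannot cleave the benzylic C2–O1 bond or the sulfonates, so C2 is untouched.

Step 9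
Reactants: 13 the (2S)-flavan bis(mesylate)
Product: 14 4-[(2S)-7-methoxy-8-(3-methylbut-2-en-1-yl)-5-(triisopropylsilyloxy)-3,4-dihydro-2H-chromen-2-yl]benzene-1,3-diol
Conditions: LDA (5 equiv), THF, −78 °C; then aq NH4Cl
Reagents that add atoms: none
Why: Known cleavage of aryl methanesulfonates by α-deprotonation and E1cB loss of sulfene, which should free both phenoxides at −78 °C, a temperature at which the ring-B phenoxides cannot open the pyran ring through a quinone methide, so C2 stays S.

Step 10
Reactants: 14 the 5-O-TIPS flavan
Product: 15 4-[(2S)-5-hydroxy-7-methoxy-8-(3-methylbut-2-en-1-yl)-3,4-dihydro-2H-chromen-2-yl]benzene-1,3-diol (target)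
Conditions: TBAF, AcOH, THF, 0 °C
Reagents that add atoms: none
Why: Fluoride-induced desilylation of the aryl TIPS ether; acetic acid keeps the liberated phenols protonated, so the base- and acid-sensitive 2',4'-dihydroxyflavan should be released without epimerisation at C2.

Compound list
1 | phloroglucinol | Oc1cc(O)cc(O)c1 | starting material
2 | prenyl bromide | CC(C)=CCBr | starting material
3 | 2-(3-methylbut-2-en-1-yl)benzene-1,3,5-triol | CC(C)=CCc1c(O)cc(O)cc1O | intermediate
4 | 2-(3-methylbut-2-en-1-yl)-5-(triisopropylsilyloxy)benzene-1,3-diol | CC(C)=CCc1c(O)cc(O[Si](C(C)C)(C(C)C)C(C)C)cc1O | intermediate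
5 | 2,4-dihydroxybenzaldehyde | O=Cc1ccc(O)cc1O | starting material
6 | 4-formyl-1,3-phenylene dimethanesulfonate | O=Cc1ccc(OS(C)(=O)=O)cc1OS(C)(=O)=O | intermediate
7 | ethynylmagnesium bromide | C#C[Mg]Br | starting material
8 | bromomagnesium 1-[2,4-bis(methanesulfonyloxy)phenyl]prop-2-yn-1-olate (magnesium alkoxide, racemic, not isolated) | C#CC(O[Mg]Br)c1ccc(OS(C)(=O)=O)cc1OS(C)(=O)=O | intermediate
9 | rac-1-[2,4-bis(methanesulfonyloxy)phenyl]prop-2-yn-1-yl acetate | C#CC(OC(C)=O)c1ccc(OS(C)(=O)=O)cc1OS(C)(=O)=O | intermediate
10 | 3-{[(1S)-1-[2,4-bis(methanesulfonyloxy)phenyl]prop-2-yn-1-yl]oxy}-2-(3-methylbut-2-en-1-yl)-5-(triisopropylsilyloxy)phenol | Oc1cc(O[Si](C(C)C)(C(C)C)C(C)C)cc(c1CC=C(C)C)O[C@H](c1ccc(OS(C)(=O)=O)cc1OS(C)(=O)=O)C#C | intermediate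
11 | 4-{(1S)-1-[3-methoxy-2-(3-methylbut-2-en-1-yl)-5-(triisopropylsilyloxy)phenoxy]prop-2-yn-1-yl}-1,3-phenylene dimethanesulfonate | COc1cc(O[Si](C(C)C)(C(C)C)C(C)C)cc(c1CC=C(C)C)O[C@H](c1ccc(OS(C)(=O)=O)cc1OS(C)(=O)=O)C#C | intermediate
12 | 4-[(2S)-7-methoxy-8-(3-methylbut-2-en-1-yl)-5-(triisopropylsilyloxy)-2H-chromen-2-yl]-1,3-phenylene dimethanesulfonate | COc1cc(O[Si](C(C)C)(C(C)C)C(C)C)c2c(c1CC=C(C)C)O[C@H](c1ccc(OS(C)(=O)=O)cc1OS(C)(=O)=O)C=C2 | intermediate
13 | 4-[(2S)-7-methoxy-8-(3-methylbut-2-en-1-yl)-5-(triisopropylsilyloxy)-3,4-dihydro-2H-chromen-2-yl]-1,3-phenylene dimethanesulfonate | COc1cc(O[Si](C(C)C)(C(C)C)C(C)C)c2c(c1CC=C(C)C)O[C@H](c1ccc(OS(C)(=O)=O)cc1OS(C)(=O)=O)CC2 | intermediate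
14 | 4-[(2S)-7-methoxy-8-(3-methylbut-2-en-1-yl)-5-(triisopropylsilyloxy)-3,4-dihydro-2H-chromen-2-yl]benzene-1,3-diol | COc1cc(O[Si](C(C)C)(C(C)C)C(C)C)c2c(c1CC=C(C)C)O[C@H](c1ccc(O)cc1O)CC2 | intermediate
15 | 4-[(2S)-5-hydroxy-7-methoxy-8-(3-methylbut-2-en-1-yl)-3,4-dihydro-2H-chromen-2-yl]benzene-1,3-diol | COc1cc(O)c2c(c1CC=C(C)C)O[C@H](c1ccc(O)cc1O)CC2 | target

Total step count: 10
Longest linear sequence: 8 steps (steps 3–10 from 2,4-dihydroxybenzaldehyde, or steps 1, 2 and 5–10 from phloroglucinol)

Steps most likely to fail

Step 7. The Lewis-acidic catalyst may ionise the doubly activated C2–O1 bond before the hindered C4a, which lies between O1 and the silyloxy group, closes the ring. That would erode the configuration at C2 or fragment the ether, and heating to force the closure would open the racemising Claisen pathway. The fallback sets out from 11 and replaces π-activation of the alkyne by a carbonyl electrophile. Hydroboration of the terminal alkyne with dicyclohexylborane, which should leave the trisubstituted prenyl alkene alone, and oxidation with H2O2 at pH 7 (buffered, to avoid β-elimination of the aryloxide) should give (3S)-3-[2,4-bis(methanesulfonyloxy)phenyl]-3-[3-methoxy-2-(3-methylbut-2-en-1-yl)-5-(triisopropylsilyloxy)phenoxy]propanal F1. Catalytic Sc(OTf)3 or PPTS in CH2Cl2 at −20 °C should then bring about intramolecular Friedel–Crafts hydroxyalkylation at C4a, the only free ortho carbon. The resulting (2S)-flavan-4-ol, 4-[(2S)-4-hydroxy-7-methoxy-8-(3-methylbut-2-en-1-yl)-5-(triisopropylsilyloxy)-3,4-dihydro-2H-chromen-2-yl]-1,3-phenylene dimethanesulfonate F2, is not isolated: it should lose water through its ring-A-stabilised C4 cation, and the sequence comes back to the route at 12. The C2–O1 bond is again never broken.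

Step 5. The electron-rich ring carbon may attack the copper allenylidene in place of oxygen, a second etherification may follow, or the ortho-substituted aryl group may weaken the facial discrimination. The fallback sets out from 6 and fixes the configuration before the C–O bond is made. Zinc–ProPhenol-catalysed asymmetric addition of trimethylsilylacetylene (Me2Zn, toluene; ligand enantiomer chosen accordingly) should give (1S)-1-[2,4-bis(methanesulfonyloxy)phenyl]-3-(trimethylsilyl)prop-2-yn-1-ol F3. K2CO3 in MeOH at 0 °C should remove the silyl group to give (1R)-1-[2,4-bis(methanesulfonyloxy)phenyl]prop-2-yn-1-ol F4, which has the same spatial arrangement (the descriptor changes only because silicon is lost). Mitsunobu etherification of excess 4 with F4 (PPh3, DIAD, toluene, 0 °C) should proceed with inversion, helped by the electron-poor ring B, and comes back to the route at 10.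

Step 2. Silylation may occur at a hydroxyl next to the prenyl group, or twice, giving isomers that are hard to separate. The fallback sets out from 1 and fixes the regiochemistry by directed metalation instead of steric discrimination. Monosilylation of excess 1 (TIPSCl, imidazole, DMF) should give 5-(triisopropylsilyloxy)benzene-1,3-diol F5. MOMCl and iPr2NEt in CH2Cl2 should give 1,3-bis(methoxymethoxy)-5-(triisopropylsilyloxy)benzene F6. n-BuLi in THF at 0 °C should lithiate the carbon between the two MOM ethers; transmetalation with CuBr·SMe2 and alkylation with 2 should give 1,3-bis(methoxymethoxy)-2-(3-methylbut-2-en-1-yl)-5-(triisopropylsilyloxy)benzene F7. Dilute HCl in MeOH at rt should remove both MOM groups without cyclising the prenyl chain, and the sequence comes back to the route at 4.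

Further compounds
F1 | step 7 | (3S)-3-[2,4-bis(methanesulfonyloxy)phenyl]-3-[3-methoxy-2-(3-methylbut-2-en-1-yl)-5-(triisopropylsilyloxy)phenoxy]propanal | COc1cc(O[Si](C(C)C)(C(C)C)C(C)C)cc(c1CC=C(C)C)O[C@H](c1ccc(OS(C)(=O)=O)cc1OS(C)(=O)=O)CC=O
F2 | step 7 | 4-[(2S)-4-hydroxy-7-methoxy-8-(3-methylbut-2-en-1-yl)-5-(triisopropylsilyloxy)-3,4-dihydro-2H-chromen-2-yl]-1,3-phenylene dimethanesulfonate (C4 epimers, not isolated) | COc1cc(O[Si](C(C)C)(C(C)C)C(C)C)c2c(c1CC=C(C)C)O[C@H](c1ccc(OS(C)(=O)=O)cc1OS(C)(=O)=O)CC2O
F3 | step 5 | (1S)-1-[2,4-bis(methanesulfonyloxy)phenyl]-3-(trimethylsilyl)prop-2-yn-1-ol | O[C@@H](c1ccc(OS(C)(=O)=O)cc1OS(C)(=O)=O)C#C[Si](C)(C)C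
F4 | step 5 | (1R)-1-[2,4-bis(methanesulfonyloxy)phenyl]prop-2-yn-1-ol | O[C@@H](c1ccc(OS(C)(=O)=O)cc1OS(C)(=O)=O)C#C
F5 | step 2 | 5-(triisopropylsilyloxy)benzene-1,3-diol | Oc1cc(O)cc(O[Si](C(C)C)(C(C)C)C(C)C)c1
F6 | step 2 | 1,3-bis(methoxymethoxy)-5-(triisopropylsilyloxy)benzene | COCOc1cc(OCOC)cc(O[Si](C(C)C)(C(C)C)C(C)C)c1
F7 | step 2 | 1,3-bis(methoxymethoxy)-2-(3-methylbut-2-en-1-yl)-5-(triisopropylsilyloxy)benzene | COCOc1cc(O[Si](C(C)C)(C(C)C)C(C)C)cc(OCOC)c1CC=C(C)C
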